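## Structural features

Locants follow the furo[3,2-c][1,2]dioxine numbering of the target 18: O1–O2 is the peroxide, then C3, C4, C4a, O5, C6 (C=O), C7, C7a.

- 18 is a 1,2-dioxane (O1, O2, C3, C4, C4a, C7a) cis-fused along C4a–C7a to a γ-butyrolactone (C4a, O5, C6, C7, C7a). C3 carries a methyl group and an unbranched 10-phenyldecyl chain; C4a carries a methyl group.
- There are three stereocentres, all R. C7a (secondary peroxide carbon) is adjacent to C4a (quaternary, lactone oxygen). C3 (quaternary, peroxide carbon) is 1,3 to C4a across the C4 methylene.
- A five-membered lactone on a six-membered ring can only be cis-fused, so C4a and C7a are tied to each other. C3 is the independent centre.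
- The O–O bond does not survive low-valent metals, phosphines, hydride reagents or stannyl radicals. C7a–H is α to the peroxide and β to the lactone carbonyl, so base can trigger retro-oxa-Michael (E1cB) or Kornblum–DeLaMare-type cleavage.
- The real difficulty is C3: its two carbon substituents (methyl and a primary alkyl chain) differ little in size, it is remote from the other centres, and a tertiary C–O–O bond cannot be corrected once made. The absolute configuration adds to this.
- The key step exploits three features. C3 has the oxidation level of a methyl ketone carbon. C4 is a methylene between two fully substituted carbons. C4a is a tertiary C–O carbon that sits 1,4 to the C6 carboxyl carbon through C7a and C7. Hence C3–C4 can be made by attack of a C4a=C4 alkene on a C3 peroxycarbenium ion, and the C4a cation that results is captured by the C6 carboxyl group to close the lactone.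

## Logic of the disconnections

**18 to 14.** The bonds cut are C3–C4 (a ring C–C bond of the dioxane) and C4a–O5 (the lactone C–O bond). Cutting here turns C3 into a ketone-level cation and C4a into an alkene carbon, so both rings and two of the three stereocentres disappear at once; 14 is acyclic and has a single stereocentre, C7a. The forward step (14 through 15, 16 and 17 to 18) must make a C–C bond to a peroxycarbenium carbon faster than the O–O bond ionises, must trap the C4a cation with the carboxyl group, and must choose one face of the planar C3.

**14 to 13.** No skeletal bond is cut; C6 is taken back from the acid to the aldehyde level. The aldehyde is needed because the step that sets C7a works through an iminium ion. The forward oxidation must spare the acid-labile peroxyketal, the O–O bond and the 1,1-disubstituted alkene.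

**13 to 12 and 9.** The bond cut is C7a–O1. A β-peroxy aldehyde is the retron of an amine-catalysed enantioselective conjugate addition of a hydroperoxide to an enal. The cut also divides the molecule into its two halves, both achiral, so the route becomes convergent and the absolute configuration comes from a catalyst. The forward step must add at the β-carbon and not at the remote alkene terminus, must stop at the peroxide and not go on to an epoxide, and must be face-selective.

**9 to 6.** The bonds cut are C3–O2 and C3–OMe; C3 goes back to the substituted carbon of a 1,1-disubstituted alkene. An α-methoxy hydroperoxide is what methanol makes from the carbonyl oxide of an ozonolysis. The forward step must place the carbonyl oxide on the disubstituted carbon and the carbonyl group on the CH2 fragment.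

**6 to 4 and 5.** The bond cut is the one between C3 and the first CH2 of the chain. This gives a primary alkyl bromide and a commercial alkenyl Grignard reagent. The forward step needs an sp3–sp2 coupling without β-hydride loss.

**4 to 1 and 2.** The bond cut is the aryl–CH2 bond. Both partners are commercial; the forward step must couple at the alkene-derived borane and leave the primary C–Br bond alone.

**12 to 10 and 11.** The bond cut is the C7=C7a double bond of the enal. Both partners are commercial; the forward step must give the E isomer and must not homologate twice.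

## Other disconnections considered

**Alternative 1:** This is the first plan that comes to mind.
- Cut: O1–C7a only.
- Forward key step: 6-exo oxa-Michael addition of a tertiary hydroperoxide onto a butenolide. The butenolide (5R)-5-methyl-5-(2-methylidene-12-phenyldodecyl)furan-2(5H)-one A1 would be hydroperoxidised at its 1,1-disubstituted alkene (Mukaiyama–Isayama conditions) to (5R)-5-[(2R)-2-hydroperoxy-2-methyl-12-phenyldodecyl]-5-methylfuran-2(5H)-one A2, which would then cyclise.
- Ground for preferring the chosen plan: in A2 the C3 centre comes from capture of O2 by a free tertiary radical that is remote from C4a and flanked by methyl and CH2 groups of similar size, so no facial bias is to be expected and the C3 epimers would have to be separated late. A1 also needs its own asymmetric construction of the quaternary C4a, which lengthens the linear sequence. The key step closes one ring and forms one bond; the chosen step closes two rings and forms two bonds.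

**Alternative 2:**
- Cut: both C–O bonds of the peroxide (O1–C7a and O2–C3) and C4a–O5.
- Forward key step: [4+2] cycloaddition of singlet oxygen to (3E,5Z)-4,6-dimethyl-16-phenylhexadeca-3,5-dienoic acid A3 to give the dihydrodioxine acid 2-[(3R,6R)-4,6-dimethyl-6-(10-phenyldecyl)-3,6-dihydro-1,2-dioxin-3-yl]acetic acid A4. Iodolactonisation would give the iodolactone A5 (the 4-iodo derivative of 18 with iodine trans to O5), followed by radical deiodination.
- Ground for preferring the chosen plan: the suprafacial cycloaddition would encode the C3/C7a relation in the diene geometry, which is attractive. But for this target the chain must be the inside substituent of the s-cis diene (5Z), the ene reaction competes at both trisubstituted alkenes, and nothing in A3 controls the absolute sense, so A4 would be racemic and need resolution. Removing iodine from A5 generates a C4 radical β to the O–O bond, which can collapse to an epoxide. The sequence after the key step is also longer.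

**Alternative 3:**
- Cut: O2–C3, the tertiary C–O bond.
- Forward key step: iodonium-induced 6-endo cyclisation of (4R,5R)-4-hydroperoxy-5-methyl-5-[(1E)-2-methyl-12-phenyldodec-1-en-1-yl]oxolan-2-one A6 onto its E-trisubstituted alkene, giving the iodide A7 (the 4-iodo derivative of 18 with iodine cis to O5), followed by deiodination.
- Ground for preferring the chosen plan: the anti addition would translate alkene geometry into the C3 configuration, the one approach that tells methyl from chain by geometry and not by size. But A6 has a secondary hydroperoxide beside the quaternary C4a and cis to the alkenyl arm. No short stereocontrolled access to it is apparent: conjugate addition of a hydroperoxide to a γ,γ-disubstituted butenolide is hindered and tends towards epoxide formation. C4a would have to be set beforehand, and the deiodination again places a radical next to the peroxide. The chosen plan sets C7a by catalysis on an unhindered enal and then closes both rings in one operation.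

Key step: step 7

## Route

Remark on the chemistry: the α-methoxy peroxyketal carbon of 9, 13, 14 and 15 is carried as a mixture of epimers, because it becomes planar in 16.

Step 1
Reactants: 1 10-bromodec-1-ene; 2 bromobenzene
Product: 4 (10-bromodecyl)benzene, via 9-(10-bromodecyl)-9-borabicyclo[3.3.1]nonane 3 (not isolated)
Conditions: 9-BBN, THF, 0 °C to rt; then 2, Pd(dppf)Cl2 (3 mol%), K3PO4 (aq), THF/DMF, 50 °C
Reagents that add atoms: none
Why: Anti-Markovnikov hydroboration of the terminal alkene followed by B-alkyl Suzuki–Miyaura coupling; oxidative addition into the aryl bromide is much faster than into the primary alkyl bromide, which is kept for step 2, and no stereocentre is formed.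

Step 2
Reactants: 4 (10-bromodecyl)benzene; 5 prop-1-en-2-ylmagnesium bromide (isopropenylmagnesium bromide, THF solution)
Product: 6 2-methyl-12-phenyldodec-1-ene
Conditions: Fe(acac)3 (5 mol%), TMEDA (10 mol%), hexamethylenetetramine (5 mol%), THF, 0 °C, slow addition of 5
Reagents that add atoms: none
Why: Iron-catalysed Kumada-type cross-coupling of a primary alkyl bromide with an alkenyl Grignard reagent; the phenyl ring and the new 1,1-disubstituted alkene are inert and no stereocentre is formed.

Step 3
Reactants: 6 2-methyl-12-phenyldodec-1-ene
Product: 9 2-hydroperoxy-2-methoxy-13-phenyltridecane (racemic), via primary ozonide 7 (not isolated), via carbonyl oxide 8 (not isolated)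
Conditions: O3 (1 equiv), CH2Cl2/MeOH (4:1), −78 °C; N2 purge; no reductive work-up; concentration below 25 °C
Reagents that add atoms: ozone, O=[O+][O-]; methanol, CO
Why: Criegee ozonolysis with solvent trapping: cycloaddition gives 7, cycloreversion places the carbonyl oxide on the more substituted carbon (8, with formaldehyde as the partner), and methanol adds to 8 to give the α-methoxy hydroperoxide; the new centre is racemic and is destroyed in step 7, and the arene does not react at −78 °C with one equivalent of ozone.

Step 4
Reactants: 10 2-methylprop-2-enal (methacrolein); 11 (triphenylphosphoranylidene)acetaldehyde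
Product: 12 (2E)-4-methylpenta-2,4-dienal
Conditions: 10 (2 equiv), toluene, 70 °C; distillation; kept cold as a stabilised solution
Reagents that add atoms: none
Why: Wittig olefination with a formyl-stabilised ylide gives the E enal; the excess of 10 suppresses a second homologation of the product.

Step 5
Reactants: 12 (2E)-4-methylpenta-2,4-dienal; 9 2-hydroperoxy-2-methoxy-13-phenyltridecane
Product: 13 (3R)-3-[(2-methoxy-13-phenyltridecan-2-yl)peroxy]-4-methylpent-4-enal (both epimers at the ketal carbon)
Conditions: (R)-2-{bis[3,5-bis(trifluoromethyl)phenyl](trimethylsilyloxy)methyl}pyrrolidine (10 mol%), PhCO2H (10 mol%), toluene, −20 °C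
Reagents that add atoms: none
Why: Amine-catalysed enantioselective conjugate peroxidation of an enal (oxa-Michael addition under iminium activation), which also joins the two halves; the diaryl(silyloxy)methyl group of the (R)-catalyst shields the Si face of the β-carbon of the E, s-trans iminium ion, so the hydroperoxide adds to the Re face and sets the future C7a as R. The acid co-catalyst and low temperature favour protonation of the enamine over its closure onto the O–O bond.

Step 6
Reactants: 13 (3R)-3-[(2-methoxy-13-phenyltridecan-2-yl)peroxy]-4-methylpent-4-enal
Product: 14 (3R)-3-[(2-methoxy-13-phenyltridecan-2-yl)peroxy]-4-methylpent-4-enoic acid (both epimers at the ketal carbon)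
Conditions: NaClO2, NaH2PO4, 2-methylbut-2-ene (excess), t-BuOH/H2O, 0 °C; used at once
Reagents that add atoms: sodium chlorite, [Na+].[O-]Cl=O
Why: Pinnick oxidation; chlorite does not attack dialkyl peroxides, the excess of 2-methylbut-2-ene removes HOCl before it can add to the isopropenyl group, and the short exposure to the cold phosphate buffer should leave the peroxyketal and the C7a centre (no base, no enolisation towards C7a) untouched.

Step 7
Reactants: 14 (3R)-3-[(2-methoxy-13-phenyltridecan-2-yl)peroxy]-4-methylpent-4-enoic acid
Product: 18 (3R,4aR,7aR)-3,4a-dimethyl-3-(10-phenyldecyl)tetrahydro-3H-furo[3,2-c][1,2]dioxin-6(4H)-one, via trimethylsilyl ester 15 (not isolated), via peroxycarbenium ion 16 (not isolated), via dioxanyl cation 17 (not isolated)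
Conditions: N,O-bis(trimethylsilyl)acetamide (BSA, 1.2 equiv), CH2Cl2, 0 °C; then TMSOTf (0.2 equiv), −78 to −40 °C; Et3N, aq NaHCO3
Reagents that add atoms: none
Why: Proposed new method: silylation gives 15, and catalytic TMSOTf removes the ketal methoxy group as MeOSiMe3 to give peroxycarbenium ion 16, in which both ketal epimers converge on a planar C3 whose chain prefers the E position, anti to the O–O bond. The isopropenyl CH2 (C4) attacks C3 in a Prins-type 6-endo-trig closure of the 1,2-dioxane through a chair with the C7a side arm and the chain equatorial and the C3 methyl axial, which gives tertiary cation 17. The silyl ester carbonyl on the C7a arm then closes the lactone by 5-exo-trig attack on C4a from the only face it can reach, cis to C7, and loss of Me3Si+ regenerates TMSOTf. The closest known reaction types are the Lewis-acid cyclisation of unsaturated monoperoxyketals through peroxycarbenium ions (C–C bond formation with alkenes, allylsilanes and enol ethers) and Prins cyclisations terminated by an internal carboxyl group. C7a is carried over from 14 untouched, C4a follows from the obligatory cis fusion, and C3 follows from the E geometry of 16 in the chair. The chair with an axial C7a arm, which would lead from E-16 to the C3 epimer, is disfavoured because lactone closure from it forces the C4a methyl syn-axial to the axial C3 substituent. The step needs C–C attack to outrun O–O heterolysis and proton loss from 17; low temperature, a non-protic silyl Lewis acid, the nucleophilic 1,1-disubstituted alkene and the neighbouring ester serve this. The C3 preference rests only on the size difference between a primary alkyl chain and methyl, so a moderate selectivity with the separable C3 epimer as the minor product is the realistic expectation.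

## Compound list

1 | 10-bromodec-1-ene | C=CCCCCCCCCBr | starting material
2 | bromobenzene | Brc1ccccc1 | starting material
3 | 9-(10-bromodecyl)-9-borabicyclo[3.3.1]nonane | BrCCCCCCCCCCB1C2CCCC1CCC2 | intermediate
4 | (10-bromodecyl)benzene | BrCCCCCCCCCCc1ccccc1 | intermediate
5 | prop-1-en-2-ylmagnesium bromide | C=C(C)[Mg]Br | starting material
6 | 2-methyl-12-phenyldodec-1-ene | C=C(C)CCCCCCCCCCc1ccccc1 | intermediate
7 | 4-methyl-4-(10-phenyldecyl)-1,2,3-trioxolane (primary ozonide, racemic) | CC1(CCCCCCCCCCc2ccccc2)COOO1 | intermediate
8 | 13-phenyltridecan-2-one O-oxide (carbonyl oxide) | CC(CCCCCCCCCCc1ccccc1)=[O+][O-] | intermediate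
9 | 2-hydroperoxy-2-methoxy-13-phenyltridecane (racemic) | COC(C)(CCCCCCCCCCc1ccccc1)OO | intermediate
10 | 2-methylprop-2-enal (methacrolein) | C=C(C)C=O | starting material
11 | (triphenylphosphoranylidene)acetaldehyde | O=CC=P(c1ccccc1)(c1ccccc1)c1ccccc1 | starting material
12 | (2E)-4-methylpenta-2,4-dienal | C=C(C)/C=C/C=O | intermediate
13 | (3R)-3-[(2-methoxy-13-phenyltridecan-2-yl)peroxy]-4-methylpent-4-enal (both ketal epimers) | O=CC[C@@H](OOC(C)(OC)CCCCCCCCCCc1ccccc1)C(C)=C | intermediate
14 | (3R)-3-[(2-methoxy-13-phenyltridecan-2-yl)peroxy]-4-methylpent-4-enoic acid (both ketal epimers) | OC(=O)C[C@@H](OOC(C)(OC)CCCCCCCCCCc1ccccc1)C(C)=C | intermediate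
15 | trimethylsilyl (3R)-3-[(2-methoxy-13-phenyltridecan-2-yl)peroxy]-4-methylpent-4-enoate (both ketal epimers) | C[Si](C)(C)OC(=O)C[C@@H](OOC(C)(OC)CCCCCCCCCCc1ccccc1)C(C)=C | intermediate
16 | (E)-{[(3R)-2-methyl-5-oxo-5-[(trimethylsilyl)oxy]pent-1-en-3-yl]oxy}(13-phenyltridecan-2-ylidene)oxidanium, triflate salt (peroxycarbenium ion) | C[Si](C)(C)OC(=O)C[C@@H](O/[O+]=C(/CCCCCCCCCCc1ccccc1)C)C(C)=C | intermediate
17 | (3R,6R)-4,6-dimethyl-6-(10-phenyldecyl)-3-{2-oxo-2-[(trimethylsilyl)oxy]ethyl}-1,2-dioxan-4-ylium, triflate salt | C[C@@]1(CCCCCCCCCCc2ccccc2)C[C+](C)[C@@H](CC(=O)O[Si](C)(C)C)OO1 | intermediate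
18 | (3R,4aR,7aR)-3,4a-dimethyl-3-(10-phenyldecyl)tetrahydro-3H-furo[3,2-c][1,2]dioxin-6(4H)-one (cis-fused 1,2-dioxane/γ-lactone) | C[C@@]1(CCCCCCCCCCc2ccccc2)C[C@@]2(C)OC(=O)C[C@H]2OO1 | target

## Step count and least certain steps

Total step count: 7. Longest linear sequence: 6 (steps 1, 2, 3, 5, 6, 7).

**Step 7 (key step, proposed new method).**
- What may go wrong: low facial discrimination at C3 during C–C bond formation, because methyl and the chain differ little. Also heterolysis of the O–O bond, or proton loss from the C4a cation, may compete with lactone closure.
- Fallback (known chemistry, C–O bond formation in place of C–C bond formation), setting out from 6 and returning at 18: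
  - A [Cu(tBu-box)](SbF6)2-catalysed carbonyl-ene reaction of 6 with methyl pyruvate (ligand enantiomer chosen for the 2R carbinol) would give methyl (2R)-2-hydroxy-2-methyl-4-methylidene-14-phenyltetradecanoate F1. Hydrogen transfer from either allylic position is acceptable, since both alkene isomers lead to the same tertiary radical later.
  - i-Bu2AlH at −78 °C would give (2R)-2-hydroxy-2-methyl-4-methylidene-14-phenyltetradecanal F2.
  - Horner–Wadsworth–Emmons olefination (triethyl phosphonoacetate, LiCl, DBU) would give ethyl (2E,4R)-4-hydroxy-4-methyl-6-methylidene-16-phenylhexadec-2-enoate F3.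
  - Mukaiyama–Isayama hydroperoxysilylation (Co(acac)2, O2, Et3SiH) would give ethyl (2E,4R)-4-hydroxy-4,6-dimethyl-16-phenyl-6-[(triethylsilyl)peroxy]hexadec-2-enoate F4 as both C6 epimers.
  - Desilylation (Bu4NF/AcOH) and amine-mediated 6-exo oxa-Michael addition (Et2NH, CF3CH2OH) would give, after separation of isomers, ethyl 2-[(3R,4R,6R)-4-hydroxy-4,6-dimethyl-6-(10-phenyldecyl)-1,2-dioxan-3-yl]acetate F5.
  - Acid-catalysed lactonisation (PPTS) of F5 returns to the route at 18.

**Step 5.**
- What may go wrong: after the addition the enamine may close onto the O–O bond, giving epoxidation with loss of the hemiketal alkoxide. Addition may also occur at the remote alkene terminus, or the adduct may revert and lose enantiopurity.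
- Fallback (ene reaction and resolution in place of catalytic conjugate addition), setting out from 6 and returning at 18:
  - Ozonolysis of 6 with reductive work-up (O3; Me2S) would give 13-phenyltridecan-2-one F6, and HC(OMe)3/MeOH/TsOH would give 2,2-dimethoxy-13-phenyltridecane F7.
  - In parallel, Schenck ene photooxygenation (O2, hν, tetraphenylporphyrin) of commercial methyl 4-methylpent-3-enoate would give, after removal of the regioisomer, methyl 3-hydroperoxy-4-methylpent-4-enoate (racemic) F8.
  - Enzymatic kinetic resolution of F8 (peroxidase- or lipase-mediated, whichever consumes the 3S enantiomer) would leave methyl (3R)-3-hydroperoxy-4-methylpent-4-enoate F9.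
  - PPTS-catalysed exchange of F9 with F7 would give methyl (3R)-3-[(2-methoxy-13-phenyltridecan-2-yl)peroxy]-4-methylpent-4-enoate F10.
  - F10 would be treated with TMSOTf (1.1 equiv) as in step 7; the ester carbonyl traps the cation and loses its methyl group, and the route is rejoined at 18.

**Step 6.**
- What may go wrong: hydrolysis of the methoxy peroxyketal in the acidic aqueous medium, or addition of HOCl to the isopropenyl group.
- Fallback (oxidation moved to after the cyclisation), setting out from 13 and returning at 18:
  - 13 itself would be treated with catalytic TMSOTf. The aldehyde oxygen traps the C4a cation and the methoxy group released from the ketal is returned to the anomeric carbon, giving (3R,4aR,7aR)-6-methoxy-3,4a-dimethyl-3-(10-phenyldecyl)hexahydro-3H-furo[3,2-c][1,2]dioxine F11 as both C6 anomers.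
  - Oxidation of this methyl acetal (mCPBA, BF3·OEt2) gives 18.

**Step 4.**
- What may go wrong: a second homologation of the product, oligomerisation of the dienal, and loss on isolation because of its volatility.
- Fallback (ester-level olefination and late oxidation), setting out from 10 and returning at 12:
  - Horner–Wadsworth–Emmons reaction of 10 with triethyl phosphonoacetate would give ethyl (2E)-4-methylpenta-2,4-dienoate F12.
  - i-Bu2AlH would give (2E)-4-methylpenta-2,4-dien-1-ol F13.
  - MnO2 in toluene would deliver 12 as a filtered solution that goes directly into step 5.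

## Further compounds

F1 | step 7 | methyl (2R)-2-hydroxy-2-methyl-4-methylidene-14-phenyltetradecanoate | C=C(CCCCCCCCCCc1ccccc1)C[C@@](C(=O)OC)(C)O
F2 | step 7 | (2R)-2-hydroxy-2-methyl-4-methylidene-14-phenyltetradecanal | C=C(CCCCCCCCCCc1ccccc1)C[C@@](C=O)(C)O
F3 | step 7 | ethyl (2E,4R)-4-hydroxy-4-methyl-6-methylidene-16-phenylhexadec-2-enoate | C=C(CCCCCCCCCCc1ccccc1)C[C@@](/C=C/C(=O)OCC)(C)O
F4 | step 7 | ethyl (2E,4R)-4-hydroxy-4,6-dimethyl-16-phenyl-6-[(triethylsilyl)peroxy]hexadec-2-enoate (both C6 epimers) | CC(OO[Si](CC)(CC)CC)(CCCCCCCCCCc1ccccc1)C[C@@](/C=C/C(=O)OCC)(C)O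
F5 | step 7 | ethyl 2-[(3R,4R,6R)-4-hydroxy-4,6-dimethyl-6-(10-phenyldecyl)-1,2-dioxan-3-yl]acetate | C[C@@]1(CCCCCCCCCCc2ccccc2)C[C@@](C)(O)[C@@H](CC(=O)OCC)OO1
F6 | step 5 | 13-phenyltridecan-2-one | CC(=O)CCCCCCCCCCc1ccccc1
F7 | step 5 | 2,2-dimethoxy-13-phenyltridecane | COC(C)(OC)CCCCCCCCCCc1ccccc1
F8 | step 5 | methyl 3-hydroperoxy-4-methylpent-4-enoate (racemic) | COC(=O)CC(OO)C(C)=C
F9 | step 5 | methyl (3R)-3-hydroperoxy-4-methylpent-4-enoate | COC(=O)C[C@@H](OO)C(C)=C
F10 | step 5 | methyl (3R)-3-[(2-methoxy-13-phenyltridecan-2-yl)peroxy]-4-methylpent-4-enoate (both ketal epimers) | COC(=O)C[C@@H](OOC(C)(OC)CCCCCCCCCCc1ccccc1)C(C)=C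
F11 | step 6 | (3R,4aR,7aR)-6-methoxy-3,4a-dimethyl-3-(10-phenyldecyl)hexahydro-3H-furo[3,2-c][1,2]dioxine (both C6 anomers) | C[C@@]1(CCCCCCCCCCc2ccccc2)C[C@@]2(C)OC(OC)C[C@H]2OO1
F12 | step 4 | ethyl (2E)-4-methylpenta-2,4-dienoate | C=C(C)/C=C/C(=O)OCC
F13 | step 4 | (2E)-4-methylpenta-2,4-dien-1-ol | C=C(C)/C=C/CO
A1 | alternative 1 | (5R)-5-methyl-5-(2-methylidene-12-phenyldodecyl)furan-2(5H)-one | C=C(CCCCCCCCCCc1ccccc1)C[C@@]2(C)OC(=O)C=C2
A2 | alternative 1 | (5R)-5-[(2R)-2-hydroperoxy-2-methyl-12-phenyldodecyl]-5-methylfuran-2(5H)-one | C[C@](CCCCCCCCCCc1ccccc1)(OO)C[C@@]2(C)OC(=O)C=C2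
A3 | alternative 2 | (3E,5Z)-4,6-dimethyl-16-phenylhexadeca-3,5-dienoic acid | OC(=O)C/C=C(\C)/C=C(/C)\CCCCCCCCCCc1ccccc1
A4 | alternative 2 | 2-[(3R,6R)-4,6-dimethyl-6-(10-phenyldecyl)-3,6-dihydro-1,2-dioxin-3-yl]acetic acid (would form as the racemate) | C[C@@]1(CCCCCCCCCCc2ccccc2)C=C(C)[C@@H](CC(=O)O)OO1
A5 | alternative 2 | 4-iodo-3,4a-dimethyl-3-(10-phenyldecyl)tetrahydro-3H-furo[3,2-c][1,2]dioxin-6(4H)-one, iodine trans to O5 (would form as the racemate) | C[C@@]1(CCCCCCCCCCc2ccccc2)[C@H](I)[C@@]2(C)OC(=O)C[C@H]2OO1
A6 | alternative 3 | (4R,5R)-4-hydroperoxy-5-methyl-5-[(1E)-2-methyl-12-phenyldodec-1-en-1-yl]oxolan-2-one | C/C(CCCCCCCCCCc1ccccc1)=C\[C@@]2(C)OC(=O)C[C@H]2OO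
A7 | alternative 3 | 4-iodo-3,4a-dimethyl-3-(10-phenyldecyl)tetrahydro-3H-furo[3,2-c][1,2]dioxin-6(4H)-one, iodine cis to O5 | C[C@@]1(CCCCCCCCCCc2ccccc2)[C@@H](I)[C@@]2(C)OC(=O)C[C@H]2OO1
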